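**Retrosynthetic overview**
1. The γ-lactone (C15–O–C16) comes from a catalyst-controlled, desymmetrising Baeyer–Villiger oxidation of a C13-spiro cyclobutanone, which sets C13. The cyclobutanone comes from a dichloroketene [2+2] on a 13(16)-exocyclic enol ether, and the enol ether (the tetrahydrofuran ring) from 5-exo-dig addition of the 9-OH to a terminal alkyne.
2. C9–C11 comes from addition of a butynyl Grignard reagent to a 6β-hydroxy-9-ketone, giving the 9α-OH.
3. Ring B comes from a [5+1] annulation of β-damascone in which C9 acts as a carbonyl 1,1-dianion. C8–C9 is made by asymmetric conjugate addition of nitromethane (a formyl-anion equivalent), and C9–C10 by a Stetter-type acyl-radical closure after a Nef reaction.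
4. Ring order: A (present in β-damascone) → B (steps 1–3) → tetrahydrofuran (step 7) → cyclobutanone (step 8) → γ-lactone (step 9).

Assumption: labdane numbering (C1–C20) is used for all bicyclic compounds, with α below and β above the decalin plane; the route is a paper design and has not been run.

**Step 1**
Reactants: 1 (E)-β-damascone; 2 nitromethane
Product: 3 (R)-3-methyl-4-nitro-1-(2,6,6-trimethylcyclohex-1-en-1-yl)butan-1-one
Conditions: MeNO2 (5 equiv), N-[3,5-bis(trifluoromethyl)phenyl]-N′-(9-deoxy-epi-quinidin-9-yl)thiourea (10 mol %), toluene, 25 °C, 72 h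
Reagents that add atoms: none
Why: Bifunctional thiourea/amine-catalysed nitro-Michael addition, in which the thiourea binds the enone carbonyl and the quinuclidine delivers the nitronate (the reversed-polarity C9 unit) to the Re face of the crotonyl β-carbon, forming C8–C9 and setting C8 as R, while the tetrasubstituted ring alkene is too hindered to react (the quinine-derived pseudo-enantiomer would give ent-3).

**Step 2**
Reactants: 3 (R)-3-methyl-4-nitro-1-(2,6,6-trimethylcyclohex-1-en-1-yl)butan-1-one
Product: 5 (R)-2-methyl-4-oxo-4-(2,6,6-trimethylcyclohex-1-en-1-yl)butanal, via sodium nitronate 4 (not isolated)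
Conditions: NaOMe (1.1 equiv), MeOH, 0 °C; then aq. TiCl3 (4.5 equiv), NH4OAc buffer (pH 5–6), 0 °C → rt; used at once
Reagents that add atoms: water, O
Why: McMurry-type reductive Nef reaction, in which trivalent titanium reduces the nitronate to the imine that hydrolyses at pH 5–6 to the aldehyde, leaving ketone and alkene untouched and avoiding the strong acid or base that would epimerise C8 or cause Paal–Knorr furan formation.

**Step 3**
Reactants: 5 (R)-2-methyl-4-oxo-4-(2,6,6-trimethylcyclohex-1-en-1-yl)butanal
Product: 6 (5S,8R,10S)-4,4,8,10-tetramethyl-trans-decalin-6,9-dione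
Conditions: (Bu4N)4[W10O32] (2 mol %), MeCN (0.01 M), 390 nm LEDs, 10 °C, Ar; minor C10 diastereomer removed by chromatography
Reagents that add atoms: none
Why: Decatungstate hydrogen-atom-transfer photocatalysis turns the aldehyde C–H into a nucleophilic acyl radical that closes ring B by a Stetter-type 6-endo-trig addition to the enone β-carbon C10 (5-exo attack at C5 is polarity-mismatched and neopentylic); a chair-like transition state with the C8 methyl equatorial places the C10 methyl axial and trans to it (10S), and hydrogen return to C5 from the α face, away from the axial C10 and C4β methyls, gives the trans fusion (5S), which is also the thermodynamic arrangement at the enolisable C5 and C8.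

**Step 4**
Reactants: 6 (5S,8R,10S)-4,4,8,10-tetramethyl-trans-decalin-6,9-dione
Product: 7 (5S,6R,8R,10S)-6β-hydroxy-4,4,8,10-tetramethyl-trans-decalin-9-one
Conditions: NaBH4 (1.0 equiv), MeOH–CH2Cl2 (1:1), −40 °C
Reagents that add atoms: none
Why: Chemoselective borohydride reduction, since the C9 carbonyl (between quaternary C10 and methyl-bearing C8) reacts far more slowly than C6, and hydride enters C6 from the α face because the β face is blocked by the syn-axial C10 and C4β methyls, giving the axial 6β-alcohol (6R).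

**Step 5**
Reactants: 7 (5S,6R,8R,10S)-6β-hydroxy-4,4,8,10-tetramethyl-trans-decalin-9-one; 8 (4-bromobut-1-yn-1-yl)trimethylsilane
Product: 11 (5S,6R,8R,9R,10S)-14,15-dinorlabd-13(16)-yne-6β,9α-diol, via Grignard reagent 9 (not isolated), via silylated diol 10 (not isolated)
Conditions: 8, Mg, THF; then 7, LaCl3·2LiCl (0.3 equiv), 9 (2.5 equiv), THF, −20 → 0 °C; then MeOH, K2CO3, rt
Reagents that add atoms: none
Why: Grignard 1,2-addition with LaCl3·2LiCl to suppress enolisation, in which the first equivalent forms the 6-alkoxide and the second attacks C9 along the equatorial β trajectory (the axial α approach meets the 1α, 5α and 7α hydrogens), giving the 9α-alcohol with the side chain equatorial (9R) as in additions to related 8α-methyl-9-oxodecalins, after which methanolysis cleaves the alkynyl C–Si bond.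

**Step 6**
Reactants: 11 (5S,6R,8R,9R,10S)-14,15-dinorlabd-13(16)-yne-6β,9α-diol
Product: 12 9α-hydroxy-14,15-dinorlabd-13(16)-yn-6β-yl acetate
Conditions: Ac2O (3 equiv), DMAP (0.2 equiv), pyridine, 50 °C
Reagents that add atoms: acetic anhydride, CC(=O)OC(C)=O
Why: DMAP-catalysed acylation, in which only the secondary 6β-OH reacts because the tertiary 9α-OH between C8 and C10 is inert, and no stereocentre is touched.

**Step 7**
Reactants: 12 9α-hydroxy-14,15-dinorlabd-13(16)-yn-6β-yl acetate
Product: 13 9α,13-epoxy-14,15-dinorlabd-13(16)-en-6β-yl acetate (spiro 2-methylenetetrahydrofuran at C9)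
Conditions: Ag2CO3 (10 mol %), toluene, 80 °C, dark; filtered through basic alumina and used crude
Reagents that add atoms: none
Why: Silver-carbonate-catalysed 5-exo-dig cycloisomerisation (intramolecular hydroalkoxylation) of the γ-hydroxy alkyne forms the hindered C13–O bond irreversibly with C9 unchanged (its C–O bond is not broken), and the basic medium keeps the exocyclic enol ether from isomerising.

**Step 8**
Reactants: 13 9α,13-epoxy-14,15-dinorlabd-13(16)-en-6β-yl acetate; 14 trichloroacetyl chloride
Product: 17 C13-spiro cyclobutanone (ring C13–C14H2–C15(=O)–C16H2; 6β-acetate; 9α,13-ether), via dichloroketene 15 (not isolated), via dichlorocyclobutanone 16 (not isolated)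
Conditions: 14 (1.5 equiv), Zn–Cu couple (2 equiv), Et2O–DME, 0 °C → rt; then Zn dust, AcOH, rt
Reagents that add atoms: none
Why: Ketene–enol ether [2+2] cycloaddition in which the ketene carbonyl carbon bonds to the nucleophilic C16 methylene and the CCl2 carbon to the oxygen-bearing C13, followed by zinc/acetic acid dechlorination to a cyclobutanone in which C13 is not stereogenic, so the facial selectivity of the cycloaddition does not matter.

**Step 9**
Reactants: 17 C13-spiro cyclobutanone
Product: 18 (5S,6R,8R,9R,10S,13S)-6β-acetoxy-9α,13-epoxylabdan-16,15-olide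
Conditions: 30% aq. H2O2 (1.5 equiv), chiral phosphoric acid 3,3′-bis(2,4,6-triisopropylphenyl)-BINOL hydrogen phosphate (10 mol %), CHCl3, −40 °C; minor 13-epimer removed by chromatography
Reagents that add atoms: hydrogen peroxide, OO
Why: Catalytic desymmetrising Baeyer–Villiger oxidation driven by ring strain, in which the chiral acid organises the Criegee adduct so that the pro-S methylene migrates (the catalyst antipode that does this is picked in a screen of both), placing oxygen between C15 and C16 and setting C13 as S under conditions that spare the acetate and the spiro ether.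

**Compound list**
1 | (E)-β-damascone, (E)-1-(2,6,6-trimethylcyclohex-1-en-1-yl)but-2-en-1-one | C/C=C/C(=O)C1=C(C)CCCC1(C)C | starting material
2 | nitromethane | C[N+](=O)[O-] | starting material
3 | (R)-3-methyl-4-nitro-1-(2,6,6-trimethylcyclohex-1-en-1-yl)butan-1-one | C[C@H](CC(=O)C1=C(C)CCCC1(C)C)C[N+](=O)[O-] | intermediate
4 | sodium nitronate of 3 | C[C@H](CC(=O)C1=C(C)CCCC1(C)C)C=[N+]([O-])[O-].[Na+] | intermediate
5 | (R)-2-methyl-4-oxo-4-(2,6,6-trimethylcyclohex-1-en-1-yl)butanal | C[C@H](CC(=O)C1=C(C)CCCC1(C)C)C=O | intermediate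
6 | (5S,8R,10S)-4,4,8,10-tetramethyl-trans-decalin-6,9-dione (5α-H, 8α-Me, 10β-Me) | O=C1C[C@@H](C)C(=O)[C@@]2(C)CCCC(C)(C)[C@H]12 | intermediate
7 | (5S,6R,8R,10S)-6β-hydroxy-4,4,8,10-tetramethyl-trans-decalin-9-one | O[C@@H]1C[C@@H](C)C(=O)[C@@]2(C)CCCC(C)(C)[C@H]12 | intermediate
8 | (4-bromobut-1-yn-1-yl)trimethylsilane | C[Si](C)(C)C#CCCBr | starting material
9 | [4-(trimethylsilyl)but-3-yn-1-yl]magnesium bromide | C[Si](C)(C)C#CCC[Mg]Br | intermediate
10 | (5S,6R,8R,9R,10S)-9β-[4-(trimethylsilyl)but-3-yn-1-yl]-4,4,8,10-tetramethyl-trans-decalin-6β,9α-diol | O[C@@H]1C[C@@H](C)[C@](O)(CCC#C[Si](C)(C)C)[C@@]2(C)CCCC(C)(C)[C@H]12 | intermediate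
11 | (5S,6R,8R,9R,10S)-14,15-dinorlabd-13(16)-yne-6β,9α-diol | O[C@@H]1C[C@@H](C)[C@](O)(CCC#C)[C@@]2(C)CCCC(C)(C)[C@H]12 | intermediate
12 | 9α-hydroxy-14,15-dinorlabd-13(16)-yn-6β-yl acetate | CC(=O)O[C@@H]1C[C@@H](C)[C@](O)(CCC#C)[C@@]2(C)CCCC(C)(C)[C@H]12 | intermediate
13 | 9α,13-epoxy-14,15-dinorlabd-13(16)-en-6β-yl acetate | CC(=O)O[C@@H]1C[C@@H](C)[C@]2(CCC(=C)O2)[C@@]2(C)CCCC(C)(C)[C@H]12 | intermediate
14 | trichloroacetyl chloride | ClC(=O)C(Cl)(Cl)Cl | starting material
15 | dichloroketene | O=C=C(Cl)Cl | intermediate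
16 | C13-spiro 2,2-dichlorocyclobutanone (ring C13–C14Cl2–C15(=O)–C16H2; both C13 epimers) | CC(=O)O[C@@H]1C[C@@H](C)[C@]2(CCC3(CC(=O)C3(Cl)Cl)O2)[C@@]2(C)CCCC(C)(C)[C@H]12 | intermediate
17 | C13-spiro cyclobutanone (ring C13–C14H2–C15(=O)–C16H2; C13 not stereogenic) | CC(=O)O[C@@H]1C[C@@H](C)[C@]2(CCC3(CC(=O)C3)O2)[C@@]2(C)CCCC(C)(C)[C@H]12 | intermediate
18 | target | CC(=O)O[C@@H]1C[C@@H](C)[C@]2(CC[C@]3(COC(=O)C3)O2)[C@@]2(C)CCCC(C)(C)[C@H]12 | target

**Totals**
Total steps: 9. Longest linear sequence: 9 (from β-damascone).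

**Three steps most likely to fail**

Step 3 (acyl-radical ring closure onto a tetrasubstituted, twisted enone carbon; decarbonylation or simple reduction may win). The fallback sets out from 5. SmI2/HMPA/t-BuOH in THF at −78 °C performs a ketyl–olefin reductive cyclisation: the aldehyde ketyl adds 6-endo to C10 and the resulting enolate is protonated at C5. This gives (5S,8R,10S)-9-hydroxy-4,4,8,10-tetramethyl-trans-decalin-6-one F1 as a C9 epimer mixture. Dess–Martin periodinane then oxidises the C9 carbinol, and the route is rejoined at 6.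

Step 4 (the C6-over-C9 hydride selectivity may be only modest). The fallback sets out from 6. LiN(i-Pr)2 (1.05 equiv, THF, −78 °C) removes a C7 proton, the only unhindered α-CH2, and masks C6 as its lithium enolate. Grignard reagent 9 with LaCl3·2LiCl then adds to C9, and aqueous work-up gives (5S,8R,9R,10S)-9α-hydroxy-9β-[4-(trimethylsilyl)but-3-yn-1-yl]-4,4,8,10-tetramethyl-trans-decalin-6-one F2. NaBH4 now meets a single ketone and the route is rejoined at 10, which K2CO3/MeOH converts to 11.

Step 9 (catalyst control over which methylene migrates in a 3,3-disubstituted, already chiral cyclobutanone is unproven, and the acid may open the 3-alkoxycyclobutanone). The fallback sets out from 17. A chiral lithium amide (lithium bis[(R)-1-phenylethyl]amide or its antipode) with Me3SiCl as in-situ quench at −100 °C deprotonates the pro-S methylene and gives the C13-spiro 15-trimethylsilyloxy-cyclobut-15(16)-ene F3. Ozonolysis (CH2Cl2–MeOH, −78 °C) with NaBH4 work-up cleaves C15=C16 to the C15 acid and C16 carbinol, the 16-hydroxy-15-oic acid F4, which lactonises with catalytic TsOH. The route is rejoined at 18.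

**Further compounds**
F1 | step 3 | (5S,8R,10S)-9-hydroxy-4,4,8,10-tetramethyl-trans-decalin-6-one (C9 epimers) | O=C1C[C@@H](C)C(O)[C@@]2(C)CCCC(C)(C)[C@H]12
F2 | step 4 | (5S,8R,9R,10S)-9α-hydroxy-9β-[4-(trimethylsilyl)but-3-yn-1-yl]-4,4,8,10-tetramethyl-trans-decalin-6-one | O=C1C[C@@H](C)[C@](O)(CCC#C[Si](C)(C)C)[C@@]2(C)CCCC(C)(C)[C@H]12
F3 | step 9 | C13-spiro 15-trimethylsilyloxy-cyclobut-15(16)-ene (6β-acetate; 9α,13-ether) | CC(=O)O[C@@H]1C[C@@H](C)[C@]2(CC[C@]3(C=C(O[Si](C)(C)C)C3)O2)[C@@]2(C)CCCC(C)(C)[C@H]12
F4 | step 9 | (13S)-6β-acetoxy-9α,13-epoxy-16-hydroxylabdan-15-oic acid | CC(=O)O[C@@H]1C[C@@H](C)[C@]2(CC[C@@](CO)(CC(=O)O)O2)[C@@]2(C)CCCC(C)(C)[C@H]12
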